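**Retrosynthetic overview**
1. Target 13 ⇐ (2S)-bis-MOM flavanone 12 by acidic acetal cleavage; 12 ⇐ racemic flavanone 11 by Ru-catalysed transfer-hydrogenation kinetic resolution (the 2R half is reduced away).
2. Ring C (the pyranone) is the only ring that is built: 6-endo oxa-Michael closure of 2′-hydroxychalcone 10; rings A and B are bought as benzene derivatives.
3. Key C–C bond (C2–C3 of the flavanone, Cα–Cβ of 10): Claisen–Schmidt aldol condensation of ring-A methyl ketone 6 with ring-B aldehyde 8.
4. 6 ⇐ 2′,6′-dihydroxy-4′-methoxyacetophenone 1 by mono-MOM protection, O-allylation, aromatic Claisen rearrangement and cross-metathesis (allyl → prenyl); the MOM group on the second ortho oxygen forces ring closure through the OH next to the prenyl group (8-prenyl, not 6-prenyl).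
5. 8 ⇐ isovanillin 7 by MOM protection.

Assumption: 1-(2,6-dihydroxy-4-methoxyphenyl)ethanone and isovanillin are taken as inexpensive catalogue chemicals; racemic compounds carry no stereodescriptors in their SMILES.

**Step 1**
Reactants: 1 1-(2,6-dihydroxy-4-methoxyphenyl)ethanone
Product: 2 1-[2-hydroxy-4-methoxy-6-(methoxymethoxy)phenyl]ethanone
Conditions: MOMCl (1.1 equiv), K2CO3 (1.5 equiv), acetone, 0 °C → rt
Reagents that add atoms: chloromethyl methyl ether (MOMCl), COCCl
Why: Williamson-type O-alkylation of one of the two equivalent phenols; after the first MOM group is on, the remaining OH is locked in a hydrogen bond to the ketone and does not react under these mild conditions, so mono-protection is clean.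

**Step 2**
Reactants: 2 1-[2-hydroxy-4-methoxy-6-(methoxymethoxy)phenyl]ethanone
Product: 3 1-[4-methoxy-2-(methoxymethoxy)-6-(prop-2-en-1-yloxy)phenyl]ethanone
Conditions: allyl bromide (1.5 equiv), K2CO3 (2 equiv), DMF, 60 °C
Reagents that add atoms: allyl bromide, C=CCBr
Why: Williamson ether synthesis on the chelated phenol, which needs the polar solvent and gentle heating, while K2CO3 is too weak to enolise the hindered methyl ketone.

**Step 3**
Reactants: 3 1-[4-methoxy-2-(methoxymethoxy)-6-(prop-2-en-1-yloxy)phenyl]ethanone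
Product: 5 1-[2-hydroxy-4-methoxy-6-(methoxymethoxy)-3-(prop-2-en-1-yl)phenyl]ethanone, via ortho-dienone 4 (not isolated)
Conditions: PhNEt2, 200 °C, Ar, 5 h
Reagents that add atoms: none
Why: Aromatic Claisen rearrangement, in which the [3,3] shift delivers the allyl group to the only free ortho carbon (the other carries the acetyl group) and dienone 4 tautomerises to the phenol, placing the side chain between the new OH and the OMe group; MOM ethers tolerate the amine solvent at this temperature.

**Step 4**
Reactants: 5 1-[2-hydroxy-4-methoxy-6-(methoxymethoxy)-3-(prop-2-en-1-yl)phenyl]ethanone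
Product: 6 1-[2-hydroxy-4-methoxy-6-(methoxymethoxy)-3-(3-methylbut-2-en-1-yl)phenyl]ethanone
Conditions: 2-methyl-2-butene (large excess), second-generation Grubbs catalyst RuCl2(=CHPh)(PCy3)(H2IMes) (5 mol %), CH2Cl2, 40 °C, sealed tube
Reagents that add atoms: 2-methyl-2-butene, CC=C(C)C
Why: Olefin cross-metathesis, in which the excess trisubstituted alkene converts the terminal allyl arene into the prenyl group with loss of propene, the phenol, aryl ketone and MOM ether being inert to the ruthenium carbene.

**Step 5**
Reactants: 7 3-hydroxy-4-methoxybenzaldehyde (isovanillin)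
Product: 8 4-methoxy-3-(methoxymethoxy)benzaldehyde
Conditions: MOMCl (1.3 equiv), K2CO3 (2 equiv), acetone, rt
Reagents that add atoms: chloromethyl methyl ether (MOMCl), COCCl
Why: Williamson-type O-alkylation that masks the acidic phenol as a hydroxide-stable MOM acetal so the aldehyde stays fully electrophilic in the aldol step.

**Step 6**
Reactants: 6 1-[2-hydroxy-4-methoxy-6-(methoxymethoxy)-3-(3-methylbut-2-en-1-yl)phenyl]ethanone; 8 4-methoxy-3-(methoxymethoxy)benzaldehyde
Product: 10 (2E)-1-[2-hydroxy-4-methoxy-6-(methoxymethoxy)-3-(3-methylbut-2-en-1-yl)phenyl]-3-[4-methoxy-3-(methoxymethoxy)phenyl]prop-2-en-1-one, via aldol adduct 9 (not isolated)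
Conditions: KOH (50% aq., 15 equiv), EtOH, 0 °C → rt, 36 h; then cold aq. NH4Cl to pH 6–7
Reagents that add atoms: none
Why: Claisen–Schmidt (crossed aldol) condensation, in which only the methyl ketone can enolise and the aldehyde has no α-hydrogen, the aldol adduct 9 losing water by E1cB to the conjugated E-enone while MOM ethers and the prenyl olefin are stable to aqueous hydroxide; any flavanone formed already here is the product of step 7.

**Step 7**
Reactants: 10 (2E)-1-[2-hydroxy-4-methoxy-6-(methoxymethoxy)-3-(3-methylbut-2-en-1-yl)phenyl]-3-[4-methoxy-3-(methoxymethoxy)phenyl]prop-2-en-1-one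
Product: 11 racemic 7-methoxy-2-[4-methoxy-3-(methoxymethoxy)phenyl]-5-(methoxymethoxy)-8-(3-methylbut-2-en-1-yl)-2,3-dihydro-4H-chromen-4-one
Conditions: NaOAc (10 equiv), EtOH/H2O 10:1, reflux, 24 h
Reagents that add atoms: none
Why: Intramolecular 6-endo oxa-Michael addition of the only free phenol (the one beside the prenyl group) gives the 8-prenyl flavanone alone, with C2 formed as a racemate, and the 6′-alkoxy group twists the enone out of conjugation so the chalcone–flavanone equilibrium lies on the flavanone side.

**Step 8**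
Reactants: 11 racemic 7-methoxy-2-[4-methoxy-3-(methoxymethoxy)phenyl]-5-(methoxymethoxy)-8-(3-methylbut-2-en-1-yl)-2,3-dihydro-4H-chromen-4-one
Product: 12 (2S)-7-methoxy-2-[4-methoxy-3-(methoxymethoxy)phenyl]-5-(methoxymethoxy)-8-(3-methylbut-2-en-1-yl)-2,3-dihydro-4H-chromen-4-one
Conditions: RuCl(p-cymene)[(R,R)-TsDPEN] (2 mol %), HCO2H/Et3N (5:2), EtOAc, 35 °C, stopped at about 55% conversion (chiral HPLC control), chromatography
Reagents that add atoms: none
Why: Noyori–Ikariya asymmetric transfer hydrogenation run as a kinetic resolution, in which the (R,R)-catalyst delivers hydride to the carbonyl face that gives the 4R alcohol, a face that is anti to the 2-aryl group only in the (2R)-ketone, so the 2R enantiomer is reduced to the cis-(2R,4R)-flavan-4-ol while the mismatched (2S)-ketone 12 is recovered in ≥98% ee (maximum yield 50%) and is not ring-opened by the weakly acidic formate medium.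

**Step 9**
Reactants: 12 (2S)-7-methoxy-2-[4-methoxy-3-(methoxymethoxy)phenyl]-5-(methoxymethoxy)-8-(3-methylbut-2-en-1-yl)-2,3-dihydro-4H-chromen-4-one
Product: 13 (2S)-5-hydroxy-2-(3-hydroxy-4-methoxyphenyl)-7-methoxy-8-(3-methylbut-2-en-1-yl)-2,3-dihydro-4H-chromen-4-one
Conditions: 3 M aq. HCl, MeOH, 40 °C, 3 h
Reagents that add atoms: none
Why: Acid-catalysed cleavage of both MOM acetals by transacetalisation to methanol, with no base present to trigger the retro-oxa-Michael ring opening that racemises 5-hydroxyflavanones, and with no free hydroxyl ortho to the prenyl group that could cyclise onto it, so C2 stays S.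

**Compound list**
1 | 1-(2,6-dihydroxy-4-methoxyphenyl)ethanone | CC(=O)c1c(O)cc(OC)cc1O | starting material
2 | 1-[2-hydroxy-4-methoxy-6-(methoxymethoxy)phenyl]ethanone | CC(=O)c1c(O)cc(OC)cc1OCOC | intermediate
3 | 1-[4-methoxy-2-(methoxymethoxy)-6-(prop-2-en-1-yloxy)phenyl]ethanone | CC(=O)c1c(OCC=C)cc(OC)cc1OCOC | intermediate
4 | racemic 2-acetyl-5-methoxy-3-(methoxymethoxy)-6-(prop-2-en-1-yl)cyclohexa-2,4-dien-1-one (ortho-dienone, not isolated) | CC(=O)C1=C(OCOC)C=C(OC)C(CC=C)C1=O | intermediate
5 | 1-[2-hydroxy-4-methoxy-6-(methoxymethoxy)-3-(prop-2-en-1-yl)phenyl]ethanone | CC(=O)c1c(O)c(CC=C)c(OC)cc1OCOC | intermediate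
6 | 1-[2-hydroxy-4-methoxy-6-(methoxymethoxy)-3-(3-methylbut-2-en-1-yl)phenyl]ethanone | CC(=O)c1c(O)c(CC=C(C)C)c(OC)cc1OCOC | intermediate
7 | 3-hydroxy-4-methoxybenzaldehyde (isovanillin) | COc1ccc(C=O)cc1O | starting material
8 | 4-methoxy-3-(methoxymethoxy)benzaldehyde | COCOc1cc(C=O)ccc1OC | intermediate
9 | racemic 3-hydroxy-1-[2-hydroxy-4-methoxy-6-(methoxymethoxy)-3-(3-methylbut-2-en-1-yl)phenyl]-3-[4-methoxy-3-(methoxymethoxy)phenyl]propan-1-one (aldol adduct, not isolated) | COCOc1cc(C(O)CC(=O)c2c(O)c(CC=C(C)C)c(OC)cc2OCOC)ccc1OC | intermediate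
10 | (2E)-1-[2-hydroxy-4-methoxy-6-(methoxymethoxy)-3-(3-methylbut-2-en-1-yl)phenyl]-3-[4-methoxy-3-(methoxymethoxy)phenyl]prop-2-en-1-one | COCOc1cc(/C=C/C(=O)c2c(O)c(CC=C(C)C)c(OC)cc2OCOC)ccc1OC | intermediate
11 | racemic 7-methoxy-2-[4-methoxy-3-(methoxymethoxy)phenyl]-5-(methoxymethoxy)-8-(3-methylbut-2-en-1-yl)-2,3-dihydro-4H-chromen-4-one | COCOc1cc(C2CC(=O)c3c(OCOC)cc(OC)c(CC=C(C)C)c3O2)ccc1OC | intermediate
12 | (2S)-7-methoxy-2-[4-methoxy-3-(methoxymethoxy)phenyl]-5-(methoxymethoxy)-8-(3-methylbut-2-en-1-yl)-2,3-dihydro-4H-chromen-4-one | COCOc1cc([C@@H]2CC(=O)c3c(OCOC)cc(OC)c(CC=C(C)C)c3O2)ccc1OC | intermediate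
13 | (2S)-5-hydroxy-2-(3-hydroxy-4-methoxyphenyl)-7-methoxy-8-(3-methylbut-2-en-1-yl)-2,3-dihydro-4H-chromen-4-one | COc1ccc([C@@H]2CC(=O)c3c(O)cc(OC)c(CC=C(C)C)c3O2)cc1O | target

**Summary**
Total step count: 9. Longest linear sequence: 8 steps (1 → 13 through steps 1–4 and 6–9); step 5 is the one-step side branch.

Three steps most likely to fail, in falling order of risk:

Step 8. The carbonyl of 11 is flanked by the peri 5-OMOM group and is very electron-rich, so transfer hydrogenation may be slow or poorly selective. The fallback sets out from racemic flavanone 11 and comes back to the route at 12. The two enantiomers of 11 are separated directly by preparative chromatography on a polysaccharide chiral stationary phase (amylose tris(3,5-dimethylphenylcarbamate), heptane/i-PrOH or supercritical CO2/MeOH). The 2S enantiomer is recognised by its CD spectrum (positive Cotton effect near 330 nm, negative near 290 nm) and carried into step 9. No new compound is made (F0).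

Step 9. Warm acid could erode the ee of the 5-hydroxyflavanone or add across the prenyl olefin during the slower cleavage of the 3′-O-MOM group. The fallback sets out from 6 and isovanillin 7 and comes back at target 13, so that only the very labile, carbonyl-chelated 5-O-MOM group has to be removed after the resolution. Ketone 6 is condensed with unprotected 7 (KOH, EtOH, rt; the meta-phenoxide is not conjugated with the aldehyde and does not switch it off), through the aldol adduct F1 (not isolated), to the free-phenol chalcone F2. NaOAc in refluxing EtOH closes this to the racemic 3′-hydroxy-5-O-MOM flavanone F3. Kinetic resolution exactly as in step 8 leaves the (2S)-flavanone F4. Pyridinium p-toluenesulfonate in MeOH at rt then removes the single peri MOM group to give 13.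

Step 6. The di-ortho-substituted ketone enolate is hindered and the aldehyde is electron-rich, so the hydroxide-mediated condensation may stall. The fallback sets out from 6 and 8 and comes back at 11. The phenoxide–enolate dianion of 6 is preformed with LiN(SiMe3)2 (2.2 equiv, THF, −78 °C) and adds to 8 in a directed aldol reaction; after NH4Cl quench the aldol adduct 9 is isolated. PPh3/DIAD (THF, 0 °C) then closes ring C by intramolecular Mitsunobu etherification of the racemic benzylic alcohol to give 11. Any chalcone 10 formed by competing elimination is converted to 11 under the step-7 conditions. No new compound is made (F0).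

**Further compounds**
F0 | step 8 | none | none
F1 | step 9 | racemic 3-hydroxy-3-(3-hydroxy-4-methoxyphenyl)-1-[2-hydroxy-4-methoxy-6-(methoxymethoxy)-3-(3-methylbut-2-en-1-yl)phenyl]propan-1-one | COc1ccc(C(O)CC(=O)c2c(O)c(CC=C(C)C)c(OC)cc2OCOC)cc1O
F2 | step 9 | (2E)-3-(3-hydroxy-4-methoxyphenyl)-1-[2-hydroxy-4-methoxy-6-(methoxymethoxy)-3-(3-methylbut-2-en-1-yl)phenyl]prop-2-en-1-one | COc1ccc(/C=C/C(=O)c2c(O)c(CC=C(C)C)c(OC)cc2OCOC)cc1O
F3 | step 9 | racemic 2-(3-hydroxy-4-methoxyphenyl)-7-methoxy-5-(methoxymethoxy)-8-(3-methylbut-2-en-1-yl)-2,3-dihydro-4H-chromen-4-one | COc1ccc(C2CC(=O)c3c(OCOC)cc(OC)c(CC=C(C)C)c3O2)cc1O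
F4 | step 9 | (2S)-2-(3-hydroxy-4-methoxyphenyl)-7-methoxy-5-(methoxymethoxy)-8-(3-methylbut-2-en-1-yl)-2,3-dihydro-4H-chromen-4-one | COc1ccc([C@@H]2CC(=O)c3c(OCOC)cc(OC)c(CC=C(C)C)c3O2)cc1O
F0 | step 6 | none | none
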